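All three flavan units come from one building block, tetra-O-benzyl-8-bromoepicatechin. The two C4–C6 interflavan bonds are then made by Friedel–Crafts alkylation, with bromine caps at C8 directing attack to C6. The building block rests on a [3+3] annulation that exploits the ortho placement of C4 and O1 on ring A (C4a, C8a). The enolate of a ring-B aryl ketone (carbonyl at C2, silyloxy group at C3) is C-benzylated at C3 by a 2-bromobenzyl bromide (C3–C4) and then O-arylated at C8a (O1–C8a) in one operation, closing ring C as a 4H-chromene. Desilylation shifts the carbonyl to C3; hydrogenation with dynamic kinetic resolution sets C2 and C3.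

Key step: step 6

Assumption: compounds 1 and 5 are taken as commercially available, and the sense of induction of the hydrogenation catalyst in step 7 is assigned by analogy with 2-alkoxycyclohexanones (the enantiomeric catalyst is used if the opposite sense is found).

Step 1
Reactants: 1 1,3-bis(benzyloxy)-5-bromobenzene
Product: 2 2,4-bis(benzyloxy)-6-bromobenzaldehyde
Conditions: POCl3, DMF, 0 → 80 °C; then H2O
Reagents that add atoms: N,N-dimethylformamide CN(C)C=O; water O
Why: Vilsmeier–Haack formylation, in which the chloroiminium ion should attack ortho to bromine and para to a benzyloxy group in preference to the more hindered position between the two benzyloxy groups.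

Step 2
Reactants: 2 2,4-bis(benzyloxy)-6-bromobenzaldehyde
Product: 3 [2,4-bis(benzyloxy)-6-bromophenyl]methanol
Conditions: NaBH4, MeOH/THF, 0 °C
Reagents that add atoms: none
Why: Borohydride reduction of the aldehyde; the benzyl ethers and the aryl bromide are inert.

Step 3
Reactants: 3 [2,4-bis(benzyloxy)-6-bromophenyl]methanol
Product: 4 1,5-bis(benzyloxy)-3-bromo-2-(bromomethyl)benzene
Conditions: CBr4, PPh3, CH2Cl2, 0 °C; used at once
Reagents that add atoms: carbon tetrabromide BrC(Br)(Br)Br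
Why: Appel reaction under neutral conditions, chosen because the electron-rich benzylic bromide is prone to solvolysis and self-alkylation.

Step 4
Reactants: 5 1-[3,4-bis(benzyloxy)phenyl]ethan-1-one
Product: 6 {1-[3,4-bis(benzyloxy)phenyl]ethenyl}oxy-triisopropylsilane
Conditions: TIPSOTf, Et3N, CH2Cl2, 0 °C → rt
Reagents that add atoms: triisopropylsilyl triflate CC(C)[Si](OS(=O)(=O)C(F)(F)F)(C(C)C)C(C)C
Why: Silyl enol ether formation by soft enolisation of a methyl ketone that has only one enolisable position.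

Step 5
Reactants: 6 {1-[3,4-bis(benzyloxy)phenyl]ethenyl}oxy-triisopropylsilane
Product: 8 1-[3,4-bis(benzyloxy)phenyl]-2-[(triisopropylsilyl)oxy]ethan-1-one, via silyloxy epoxide 7 (not isolated)
Conditions: mCPBA, CH2Cl2, 0 °C
Reagents that add atoms: 3-chloroperoxybenzoic acid OOC(=O)c1cccc(Cl)c1
Why: Rubottom oxidation, in which epoxidation of the enol ether gives 7, which opens to the oxocarbenium ion and rearranges by 1,4-silyl migration to the α-silyloxy ketone.

Step 6
Reactants: 8 1-[3,4-bis(benzyloxy)phenyl]-2-[(triisopropylsilyl)oxy]ethan-1-one; 4 1,5-bis(benzyloxy)-3-bromo-2-(bromomethyl)benzene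
Product: 11 racemic 5,7-bis(benzyloxy)-2-[3,4-bis(benzyloxy)phenyl]chroman-3-one, via C-benzylated ketone 9 (not isolated), via silyl enol ether chromene 10 (not isolated)
Conditions: NaOt-Bu (2.5 equiv), CuI (10 mol %), 1,10-phenanthroline (20 mol %), THF/toluene, 0 → 100 °C; then TBAF, AcOH, 0 °C
Reagents that add atoms: none
Why: The sodium enolate of 8 is C-benzylated at C3 by the benzylic bromide of 4 (SN2, forms C3–C4) to give 9; a second deprotonation gives the tetrasubstituted enolate, whose oxygen is coupled with the ortho aryl bromide by monovalent copper (oxidative addition at C8a–Br, reductive elimination, forms O1–C8a) to give 4H-chromene 10, and fluoride then frees the C3 enol, which tautomerises to ketone 11. The closest known reaction type is the copper-catalysed domino C-benzylation/O-arylation of enolates with 2-bromobenzyl bromides (Ullmann-type enolate O-arylation). Ring C closes by intramolecular C(sp2)–O coupling through a six-membered transition state (6-exo attack of O1 on C8a); no other ring is formed. The only stereocentre created, C2 of 11, is deliberately left racemic and configurationally labile, because step 7 sets C2 and C3 together. The step needs C- over O-benzylation (sodium enolate in THF, soft benzylic bromide), mono- over dialkylation (one equivalent of 4, hindered second enolate) and O- over C-arylation (C-arylation would need a four-membered ring); enolate geometry should not matter because the isomers equilibrate under the basic conditions.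

Step 7
Reactants: 11 racemic 5,7-bis(benzyloxy)-2-[3,4-bis(benzyloxy)phenyl]chroman-3-one
Product: 12 (2R,3R)-5,7-bis(benzyloxy)-2-[3,4-bis(benzyloxy)phenyl]chroman-3-ol (5,7,3′,4′-tetra-O-benzyl-(−)-epicatechin)
Conditions: H2 (8 atm), RuCl2[(S)-xylbinap][(S)-daipen] (0.5 mol %), KOt-Bu (5 mol %), i-PrOH/toluene, 25 °C
Reagents that add atoms: none
Why: Noyori asymmetric hydrogenation with dynamic kinetic resolution, in which C2 racemises by base-mediated enolisation faster than the ketone is reduced and the chiral ruthenium hydride should reduce the (2R) ketone from the face opposite the C2 aryl group, so that the catalyst sets C2 (R) and C3 (R) together as the 2,3-cis alcohol.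

Step 8
Reactants: 12 (2R,3R)-5,7-bis(benzyloxy)-2-[3,4-bis(benzyloxy)phenyl]chroman-3-ol
Product: 13 5,7,3′,4′-tetra-O-benzyl-8-bromo-(−)-epicatechin
Conditions: NBS (1.0 equiv), CH2Cl2, −40 → 0 °C
Reagents that add atoms: N-bromosuccinimide O=C1CCC(=O)N1Br
Why: Electrophilic aromatic bromination at C8, the most nucleophilic position of a 5,7-dialkoxyflavan, which blocks C8 in the later couplings.

Step 9
Reactants: 13 5,7,3′,4′-tetra-O-benzyl-8-bromo-(−)-epicatechin
Product: 14 5,7,3′,4′-tetra-O-benzyl-8-bromo-4β-(2-ethoxyethoxy)-(−)-epicatechin (2,3-cis, 3,4-trans)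
Conditions: DDQ, 2-ethoxyethanol, CH2Cl2, rt
Reagents that add atoms: 2-ethoxyethanol CCOCCO
Why: Benzylic oxidation by DDQ (hydride abstraction from C4 gives the flavan-4-yl cation stabilised by ring A), trapped by the alcohol trans to the C3 hydroxyl, which sets the 4β configuration of the leaving group.

Step 10
Reactants: 14 5,7,3′,4′-tetra-O-benzyl-8-bromo-4β-(2-ethoxyethoxy)-(−)-epicatechin
Product: 15 5,7,3′,4′-tetra-O-benzyl-6,8-dibromo-4β-(2-ethoxyethoxy)-(−)-epicatechin
Conditions: NBS (1.1 equiv), CH2Cl2, −20 → 0 °C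
Reagents that add atoms: N-bromosuccinimide O=C1CCC(=O)N1Br
Why: Electrophilic aromatic bromination at C6, the only free activated position of ring A, which caps the future top unit against self-condensation in step 12.

Step 11
Reactants: 14 5,7,3′,4′-tetra-O-benzyl-8-bromo-4β-(2-ethoxyethoxy)-(−)-epicatechin; 13 5,7,3′,4′-tetra-O-benzyl-8-bromo-(−)-epicatechin
Product: 16 5,7,3′,4′-tetra-O-benzyl-8-bromoepicatechin-(4β→6)-5,7,3′,4′-tetra-O-benzyl-8-bromoepicatechin
Conditions: TMSOTf (0.3 equiv), 13 (4 equiv), CH2Cl2, −78 °C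
Reagents that add atoms: none
Why: Friedel–Crafts alkylation, in which TMSOTf ionises the C4 acetal of 14 and C6 of 13 (C8 blocked by bromine) should attack the cation from the β face, anti to the α-oriented C3 hydroxyl and C2 aryl group, setting the 3,4-trans (4β) stereocentre, while the excess of 13 suppresses self-condensation of 14.

Step 12
Reactants: 15 5,7,3′,4′-tetra-O-benzyl-6,8-dibromo-4β-(2-ethoxyethoxy)-(−)-epicatechin; 16 5,7,3′,4′-tetra-O-benzyl-8-bromoepicatechin-(4β→6)-5,7,3′,4′-tetra-O-benzyl-8-bromoepicatechin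
Product: 17 5,7,3′,4′-tetra-O-benzyl-6,8-dibromoepicatechin-(4β→6)-5,7,3′,4′-tetra-O-benzyl-8-bromoepicatechin-(4β→6)-5,7,3′,4′-tetra-O-benzyl-8-bromoepicatechin
Conditions: TMSOTf (0.3 equiv), CH2Cl2, −78 → −40 °C
Reagents that add atoms: none
Why: Friedel–Crafts alkylation, in which the cation from 15 cannot self-condense (C6 and C8 brominated) and the only free activated position of 16, C6 of its upper unit, should attack from the β face, anti to the C3 hydroxyl, to set the second 4β stereocentre.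

Step 13
Reactants: 17 protected, brominated trimer
Product: 18 epicatechin-(4β→6)-epicatechin-(4β→6)-epicatechin (CNP0163146.2)
Conditions: H2 (1 atm), Pd(OH)2/C, Et3N, THF/MeOH/H2O, rt
Reagents that add atoms: none
Why: Hydrogenolysis of the twelve benzyl ethers and four aryl C–Br bonds over Pd(OH)2/C, which touches no stereocentre, with Et3N taking up the HBr that would otherwise endanger the acid-labile interflavan bonds.

Compound list
1 | 1,3-bis(benzyloxy)-5-bromobenzene | Brc1cc(OCc2ccccc2)cc(OCc2ccccc2)c1 | starting material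
2 | 2,4-bis(benzyloxy)-6-bromobenzaldehyde | O=Cc1c(Br)cc(OCc2ccccc2)cc1OCc1ccccc1 | intermediate
3 | [2,4-bis(benzyloxy)-6-bromophenyl]methanol | OCc1c(Br)cc(OCc2ccccc2)cc1OCc1ccccc1 | intermediate
4 | 1,5-bis(benzyloxy)-3-bromo-2-(bromomethyl)benzene | BrCc1c(Br)cc(OCc2ccccc2)cc1OCc1ccccc1 | intermediate
5 | 1-[3,4-bis(benzyloxy)phenyl]ethan-1-one | CC(=O)c1ccc(OCc2ccccc2)c(OCc2ccccc2)c1 | starting material
6 | {1-[3,4-bis(benzyloxy)phenyl]ethenyl}oxy-triisopropylsilane | C=C(O[Si](C(C)C)(C(C)C)C(C)C)c1ccc(OCc2ccccc2)c(OCc2ccccc2)c1 | intermediate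
7 | 2-[3,4-bis(benzyloxy)phenyl]-2-[(triisopropylsilyl)oxy]oxirane (racemic) | CC(C)[Si](OC1(CO1)c1ccc(OCc2ccccc2)c(OCc2ccccc2)c1)(C(C)C)C(C)C | intermediate (not isolated)
8 | 1-[3,4-bis(benzyloxy)phenyl]-2-[(triisopropylsilyl)oxy]ethan-1-one | O=C(CO[Si](C(C)C)(C(C)C)C(C)C)c1ccc(OCc2ccccc2)c(OCc2ccccc2)c1 | intermediate
9 | 1-[3,4-bis(benzyloxy)phenyl]-3-[2,4-bis(benzyloxy)-6-bromophenyl]-2-[(triisopropylsilyl)oxy]propan-1-one (racemic) | O=C(c1ccc(OCc2ccccc2)c(OCc2ccccc2)c1)C(O[Si](C(C)C)(C(C)C)C(C)C)Cc1c(Br)cc(OCc2ccccc2)cc1OCc1ccccc1 | intermediate (not isolated)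
10 | 5,7-bis(benzyloxy)-2-[3,4-bis(benzyloxy)phenyl]-3-[(triisopropylsilyl)oxy]-4H-chromene | CC(C)[Si](OC1=C(c2ccc(OCc3ccccc3)c(OCc3ccccc3)c2)Oc2cc(OCc3ccccc3)cc(OCc3ccccc3)c2C1)(C(C)C)C(C)C | intermediate (not isolated)
11 | racemic 5,7-bis(benzyloxy)-2-[3,4-bis(benzyloxy)phenyl]chroman-3-one | O=C1Cc2c(OCc3ccccc3)cc(OCc3ccccc3)cc2OC1c1ccc(OCc2ccccc2)c(OCc2ccccc2)c1 | intermediate
12 | (2R,3R)-5,7-bis(benzyloxy)-2-[3,4-bis(benzyloxy)phenyl]chroman-3-ol (5,7,3′,4′-tetra-O-benzyl-(−)-epicatechin) | C(c1ccccc1)Oc1cc(OCc2ccccc2)c2c(c1)O[C@H](c1ccc(OCc3ccccc3)c(OCc3ccccc3)c1)[C@H](O)C2 | intermediate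
13 | 5,7,3′,4′-tetra-O-benzyl-8-bromo-(−)-epicatechin | C(c1ccccc1)Oc1cc(OCc2ccccc2)c2c(c1Br)O[C@H](c1ccc(OCc3ccccc3)c(OCc3ccccc3)c1)[C@H](O)C2 | intermediate
14 | 5,7,3′,4′-tetra-O-benzyl-8-bromo-4β-(2-ethoxyethoxy)-(−)-epicatechin | C(c1ccccc1)Oc1cc(OCc2ccccc2)c2c(c1Br)O[C@H](c1ccc(OCc3ccccc3)c(OCc3ccccc3)c1)[C@H](O)[C@H]2OCCOCC | intermediate
15 | 5,7,3′,4′-tetra-O-benzyl-6,8-dibromo-4β-(2-ethoxyethoxy)-(−)-epicatechin | C(c1ccccc1)Oc1c(Br)c(OCc2ccccc2)c2c(c1Br)O[C@H](c1ccc(OCc3ccccc3)c(OCc3ccccc3)c1)[C@H](O)[C@H]2OCCOCC | intermediate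
16 | 5,7,3′,4′-tetra-O-benzyl-8-bromoepicatechin-(4β→6)-5,7,3′,4′-tetra-O-benzyl-8-bromoepicatechin | c1c(OCc4ccccc4)c(Br)c2c(c1OCc4ccccc4)[C@H](c1c(OCc4ccccc4)c(Br)c3c(c1OCc4ccccc4)C[C@@H](O)[C@@H](c1ccc(OCc4ccccc4)c(OCc4ccccc4)c1)O3)[C@@H](O)[C@@H](c1ccc(OCc4ccccc4)c(OCc4ccccc4)c1)O2 | intermediate
17 | 5,7,3′,4′-tetra-O-benzyl-6,8-dibromoepicatechin-(4β→6)-5,7,3′,4′-tetra-O-benzyl-8-bromoepicatechin-(4β→6)-5,7,3′,4′-tetra-O-benzyl-8-bromoepicatechin | C(c5ccccc5)Oc1c(Br)c(OCc5ccccc5)c2c(c1Br)O[C@H](c1ccc(OCc5ccccc5)c(OCc5ccccc5)c1)[C@H](O)[C@H]2c1c(OCc4ccccc4)c(Br)c2c(c1OCc4ccccc4)[C@H](c1c(OCc4ccccc4)c(Br)c3c(c1OCc4ccccc4)C[C@@H](O)[C@@H](c1ccc(OCc4ccccc4)c(OCc4ccccc4)c1)O3)[C@@H](O)[C@@H](c1ccc(OCc4ccccc4)c(OCc4ccccc4)c1)O2 | intermediate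
18 | epicatechin-(4β→6)-epicatechin-(4β→6)-epicatechin (CNP0163146.2) | Oc1cc(O)c2c(c1)O[C@H](c1ccc(O)c(O)c1)[C@H](O)[C@H]2c1c(O)cc2c(c1O)[C@H](c1c(O)cc3c(c1O)C[C@@H](O)[C@@H](c1ccc(O)c(O)c1)O3)[C@@H](O)[C@@H](c1ccc(O)c(O)c1)O2 | target

Total step count: 13. Longest linear sequence: 10 steps (steps 1, 2, 3, 6, 7, 8, 9, 10, 12, 13).

Steps most likely to fail

Step 6. O-benzylation or double benzylation may compete with the wanted C-benzylation. The hindered tetrasubstituted enolate may also lose its aryl bromine by protodebromination, or suffer silyl migration, faster than the copper-mediated ring closure. The fallback separates the two bond formations and closes ring C at the alcohol oxidation level. It sets out from 8 and 4, which are combined with LiN(SiMe3)2 in THF at −78 °C, and 9 is isolated. NaBH4 reduces 9 to 1-[3,4-bis(benzyloxy)phenyl]-3-[2,4-bis(benzyloxy)-6-bromophenyl]-2-[(triisopropylsilyl)oxy]propan-1-ol F1. Palladium-catalysed intramolecular etherification (Pd(OAc)2, 2-(di-tert-butylphosphino)-1,1′-binaphthyl, Cs2CO3, toluene, 80 °C) should give 5,7-bis(benzyloxy)-2-[3,4-bis(benzyloxy)phenyl]-3-[(triisopropylsilyl)oxy]chromane F2. TBAF frees 5,7-bis(benzyloxy)-2-[3,4-bis(benzyloxy)phenyl]chroman-3-ol F3 as a mixture of racemic diastereomers, and Dess–Martin periodinane oxidises it back into the route at 11.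

Step 7. Racemisation at C2 may be slower than reduction, or facial discrimination may be poor, which would erode enantiomeric and diastereomeric purity; the basic medium may also degrade the enolisable ketone. The fallback sets out from 11, which is reduced with LiBH(s-Bu)3 in THF at −78 °C (hydride anti to the C2 aryl group) to racemic cis-5,7-bis(benzyloxy)-2-[3,4-bis(benzyloxy)phenyl]chroman-3-ol F4. Esterification with (S)-2-methoxy-2-phenylacetic acid (DCC, DMAP) gives two diastereomeric esters, which are separated. The (2R,3R)-chroman-3-yl (S)-2-methoxy-2-phenylacetate F5 is saponified (LiOH, THF/H2O) to rejoin the route at 12.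

Step 12. Attack by the hindered C6 of 16 may be slow, so that acid-induced scission and scrambling of the interflavan bond already present, and decay of the cation, compete. The fallback changes the leaving group and the mode of activation. It sets out from 15, which is converted with benzyl mercaptan and BF3·OEt2 into 5,7,3′,4′-tetra-O-benzyl-4β-(benzylthio)-6,8-dibromo-(−)-epicatechin F6. F6 is then activated with AgBF4 (thiophilic, no strong free acid) in CH2Cl2 at 0 °C in the presence of 16, coming back to the route at 17.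

Further compounds
F1 | step 6 | 1-[3,4-bis(benzyloxy)phenyl]-3-[2,4-bis(benzyloxy)-6-bromophenyl]-2-[(triisopropylsilyl)oxy]propan-1-ol (racemic diastereomer mixture) | OC(c1ccc(OCc2ccccc2)c(OCc2ccccc2)c1)C(O[Si](C(C)C)(C(C)C)C(C)C)Cc1c(Br)cc(OCc2ccccc2)cc1OCc1ccccc1
F2 | step 6 | 5,7-bis(benzyloxy)-2-[3,4-bis(benzyloxy)phenyl]-3-[(triisopropylsilyl)oxy]chromane (racemic cis/trans mixture) | CC(C)[Si](OC1Cc2c(OCc3ccccc3)cc(OCc3ccccc3)cc2OC1c1ccc(OCc2ccccc2)c(OCc2ccccc2)c1)(C(C)C)C(C)C
F3 | step 6 | 5,7-bis(benzyloxy)-2-[3,4-bis(benzyloxy)phenyl]chroman-3-ol (racemic cis/trans mixture) | OC1Cc2c(OCc3ccccc3)cc(OCc3ccccc3)cc2OC1c1ccc(OCc2ccccc2)c(OCc2ccccc2)c1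
F4 | step 7 | racemic cis-5,7-bis(benzyloxy)-2-[3,4-bis(benzyloxy)phenyl]chroman-3-ol (both enantiomers shown) | C(c1ccccc1)Oc1cc(OCc2ccccc2)c2c(c1)O[C@H](c1ccc(OCc3ccccc3)c(OCc3ccccc3)c1)[C@H](O)C2.C(c1ccccc1)Oc1cc(OCc2ccccc2)c2c(c1)O[C@@H](c1ccc(OCc3ccccc3)c(OCc3ccccc3)c1)[C@@H](O)C2
F5 | step 7 | (2R,3R)-5,7-bis(benzyloxy)-2-[3,4-bis(benzyloxy)phenyl]chroman-3-yl (S)-2-methoxy-2-phenylacetate | C(c1ccccc1)Oc1cc(OCc2ccccc2)c2c(c1)O[C@H](c1ccc(OCc3ccccc3)c(OCc3ccccc3)c1)[C@H](OC(=O)[C@@H](OC)c1ccccc1)C2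
F6 | step 12 | 5,7,3′,4′-tetra-O-benzyl-4β-(benzylthio)-6,8-dibromo-(−)-epicatechin | C(c1ccccc1)Oc1c(Br)c(OCc2ccccc2)c2c(c1Br)O[C@H](c1ccc(OCc3ccccc3)c(OCc3ccccc3)c1)[C@H](O)[C@H]2SCc1ccccc1
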